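**Assumption:** the C1–C1' axis is drawn without a descriptor, so the target is taken as the racemate of its two atropisomers and no step has to control the axis.

## Analysis of the target

The target 28 is a 1,1'-binaphthalene. Half A carries OH on C2, OMe on C4, OH on C5 and methyl on C7; half B carries methyl on C2', OH on C4', OMe on C5' and OH on C6'; the two are joined by the C1–C1' bond. There is no stereocentre. The only stereogenic element is the C1–C1' axis, flanked by the C2 hydroxyl, the C2' methyl and the peri positions C8 and C8', and it is left unconfigured. Each half has a methoxy group peri to a free hydroxyl (C4/C5 and C5'/C4'), so two methyl ethers must be kept while four phenols are released. The free tetraphenol is electron-rich and prone to air oxidation, so it should appear only in the last step. The difficulty lies in the defined oxygenation of two different naphthalenes and in the hindered bond between them, which is poorly suited to a late cross-coupling of two finished partners. The strategy rests on the fact that C1' and C4' of half B both sit on the ring that carries C5' (OMe) and C6' (OH), through the fusion carbons C8a' and C4a'. C1' and C4' can therefore be C3 and the carbonyl carbon of a phthalide that already bears half A, and C2' (with its methyl) and C3' can be the β- and α-carbons of a crotonate.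

## Retrosynthetic reasoning

**28 from 27.** The three benzylic C–O bonds are cut last. Only oxygens that are free in the target are benzylated, the two methoxy groups pass through untouched, and hydrogenolysis is neutral, so the sensitive tetraphenol is formed in the final operation.

**27 from 25 via 26.** C3' carries hydrogen in 27 and a tert-butoxycarbonyl group in 25. That ester is what makes C3' nucleophilic in the ring-forming step, so it is treated as a traceless activating group. Forward, acidolysis gives acid 26, and protodecarboxylation is helped by the ortho hydroxyl on C4' and the ortho methyl on C2'.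

**25 from 21 and 22.** The C1'–C4' ring is opened at C1'–C2' and C3'–C4'. These bonds are chosen because they leave a phthalide (21), in which C1' is an acidic benzylic carbon and C4' an acyl carbon, and a four-carbon ester (22) that supplies C2', its methyl and C3' in one piece. Regiochemistry then follows from polarity alone. The hindered biaryl bond does not have to be made between two aromatic rings: it exists in 21 as an ordinary bond from a naphthalene to an sp3 carbon and becomes an axis only when the new ring aromatises. Forward, the anion of 21 must add to 22, the ester enolate must close onto the lactone carbonyl, and dehydration must aromatise the ring.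

**21 from 18 and 12.** The bond between the future C1' and C1 of half A and the lactone C–O bond are cut. This gives benzamide 18, whose amide directs metalation to its only free ortho position (aryllithium 19), and aldehyde 12. Carbinol 20 closes to the lactone with loss of the amine.

**18 from 13.** The amide comes from acid 16, the acid from ester 15, and the two ether groups are put on one after the other (14, then 15). The hydroxyl next to the ester of 13 is tied up in a hydrogen bond, so the other one is benzylated first.

**12 from 10 via 11.** The formyl carbon is removed from C1, the most nucleophilic position of 11 (α, ortho to one oxygen and para to the other). Benzyl ether 11 comes from naphthol 10.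

**10 from 7 and 3.** The C1–C4 ring of half A is opened at C1–C8a and C4–C4a: a [4+2] cycloaddition of aryne 8, released from 7, with diene 3. The benzyloxy group of 8 polarises the aryne so that the ketene-acetal carbon of 3 ends next to it. This places OMe on C4 peri to the benzyloxy group and leaves the C2 oxygen as a free hydroxyl, already differentiated from the methyl ether.

**7 from 4, and 3 from 1.** Triflate 7 comes from orcinol 4 by iodination between the two hydroxyls (5), benzylation of one hydroxyl (6) and triflation of the other. Diene 3 comes from ketene acetal 1 by C-acetylation (2) and silylation.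

## Alternatives that were turned down

**Alternative 1: aryne cycloaddition that builds the dioxygenated ring of half A on a finished half B.**
- Disconnection: C1–C8a and C4–C4a of half A.
- Forward key step: an alkoxy-aryne, released from an ortho-iodoaryl triflate by a silylmethyl Grignard reagent, adds to diene A1, a ketene-acetal silyloxy diene carrying half B on its terminal carbon. Loss of one methoxy group as the alcohol and of the silyl group gives binaphthol A2.
- For it: the cycloaddition type and its control by the alkoxy group are the same as those used here for half A. A2 needs only hydrogenolysis to reach the target, so its endgame is shorter than the chosen one, which must first remove an ester. On that point it is stronger.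
- Against it: the carbon of A1 that must bond to the aryne bears a naphthyl group flanked by the C2' methyl and the C8' peri hydrogen. The s-cis conformation and the approach to that carbon are both hindered, and an aryne then diverts to [2+2] addition at the open ketene-acetal double bond or to ene-type reactions. A1 also presupposes a complete synthesis of the half B naphthalene, including its own C1'–C4' ring, followed by homologation at C1'. The overall step count is therefore not lower, and the least controllable step consumes the most advanced intermediate.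
- Comparison: the chosen route makes the hindered bond as a carbinol from two simple partners and uses a small, commercial ester in the ring-forming step, at the cost of two extra steps at the end.

**Alternative 2: amine-catalysed arene-forming aldol condensation.**
- Disconnection: C1'–C2' only, with C2' carrying a formyl group in place of the methyl.
- Forward key step: keto aldehyde A3, a diaryl ketone with a 4-oxobutanal chain in the ortho position, is treated with a secondary amine and a carboxylic acid. The enamine carbon C2' attacks the diaryl ketone carbon C1', and dehydration with enolisation of the C4' ketone gives naphthol aldehyde A4.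
- For it: the step is catalytic and needs no strong base. Arene-forming aldol condensations are an established entry to hindered biaryls, and a chiral amine could set the axis enantioselectively. The chosen route cannot do that, so this alternative is stronger there; for a target without a configured axis it brings no gain.
- Against it: the electrophile is a diaryl ketone shielded by three ortho substituents and deactivated by the ortho and para oxygen donors of half A. The 1,4-keto aldehyde has easier outlets, such as cyclodehydration to a furan and self-condensation. A4 carries a formyl group where the target has methyl, so a deoxygenation is added. A3 itself needs the ketone oxidation level at C1' and a differentiated four-carbon keto aldehyde chain on the neighbouring position, which costs more steps than phthalide 21.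
- Comparison: the chosen route puts the methyl on C2' directly and takes C2' and C3' from one commercial reagent. The price is a strongly basic step.

**Alternative 3: one-carbon ring expansion of an arylindanone.**
- Disconnection: C2'–C3' and C3'–C4', with C3' inserted as a single carbon.
- Forward key step: a dihalocarbene, made from a haloform and a bulky alkoxide, cyclopropanates silyl enol ether A5 of a 3-aryl-2-methylindanone. The adduct opens with loss of halide and the silyl group to give 2-bromo-1-naphthol A6.
- For it: ring expansion of indanone enol ethers to 2-halo-1-naphthols is known chemistry. The bromine of A6 would fall away in the final hydrogenolysis together with the benzyl groups, so the endgame is at least as short as the chosen one and avoids the decarboxylation.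
- Against it: the carbene is an electrophile and A5 contains two very electron-rich naphthalene and benzene rings that compete with a tetrasubstituted enol ether shielded by the neighbouring aryl group. The indanone behind A5 must be closed onto the position beside the C5' methoxy group, in competition with closure onto the more nucleophilic naphthalene of half A at its peri carbon C8. That makes the precursor longer and less certain than phthalide 21.
- Comparison: the chosen annulation has only one place to react, fixed by polarity, and its precursor is reached by one directed metalation. In exchange it needs the ester removal that this alternative avoids.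

Key step: step 14

## Route

Step 1
Reactants: 1 1,1-dimethoxyethene
Product: 2 4,4-dimethoxybut-3-en-2-one
Conditions: CH3COCl, Et3N, Et2O, 0 °C to rt
Reagents that add atoms: acetyl chloride, CC(=O)Cl
Why: C-acylation of the nucleophilic ketene acetal carbon followed by loss of HCl (addition–elimination) gives the push–pull enone; the amine keeps the acid-sensitive acetal from polymerising.

Step 2
Reactants: 2 4,4-dimethoxybut-3-en-2-one
Product: 3 [(4,4-dimethoxybuta-1,3-dien-2-yl)oxy](trimethyl)silane
Conditions: LiN(i-Pr)2, THF, −78 °C; then Me3SiCl, −78 °C to rt; distilled and used at once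
Reagents that add atoms: chlorotrimethylsilane, C[Si](C)(C)Cl
Why: Kinetic enolisation of the methyl ketone (its only enolisable position) and O-silylation give the silyl enol ether, a standard preparation of electron-rich dienes.

Step 3
Reactants: 4 5-methylbenzene-1,3-diol (orcinol)
Product: 5 2-iodo-5-methylbenzene-1,3-diol
Conditions: I2, NaHCO3, H2O/THF, 0 °C
Reagents that add atoms: iodine, II
Why: Electrophilic aromatic iodination of the resorcinol under bicarbonate conditions is expected at the carbon between the two hydroxyls, as for resorcinol itself.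

Step 4
Reactants: 5 2-iodo-5-methylbenzene-1,3-diol
Product: 6 3-(benzyloxy)-2-iodo-5-methylphenol
Conditions: BnBr (1.0 equiv), K2CO3, acetone, rt; unreacted 5 recovered
Reagents that add atoms: benzyl bromide, BrCc1ccccc1
Why: Williamson etherification of one of two equivalent phenols; the outcome is statistical, the monoether is separated from diol and diether, and the diol is recycled.

Step 5
Reactants: 6 3-(benzyloxy)-2-iodo-5-methylphenol
Product: 7 3-(benzyloxy)-2-iodo-5-methylphenyl trifluoromethanesulfonate
Conditions: (CF3SO2)2O, pyridine, CH2Cl2, 0 °C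
Reagents that add atoms: trifluoromethanesulfonic anhydride, O=S(=O)(OS(=O)(=O)C(F)(F)F)C(F)(F)F
Why: O-sulfonylation of the phenol gives the ortho-iodoaryl triflate, a standard aryne precursor.

Step 6
Reactants: 7 3-(benzyloxy)-2-iodo-5-methylphenyl trifluoromethanesulfonate; 3 [(4,4-dimethoxybuta-1,3-dien-2-yl)oxy](trimethyl)silane
Product: 10 5-(benzyloxy)-4-methoxy-7-methylnaphthalen-2-ol, via aryne 8 (not isolated), via dihydronaphthalene cycloadduct 9 (not isolated)
Conditions: n-BuLi (1.1 equiv) added to 7 and 3 (2.5 equiv), THF, −78 °C to rt; then 1 M HCl, THF, rt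
Reagents that add atoms: none
Why: Iodine–lithium exchange and loss of triflate give aryne 8, which undergoes an aryne Diels–Alder reaction with 3; the benzyloxy group polarises the aryne so that the nucleophilic CH2 terminus of the diene bonds to the remote aryne carbon and the ketene-acetal carbon to the one next to the benzyloxy group. Acid hydrolysis of the silyl enol ether and loss of methanol from 9 aromatise the ring, leaving OMe on C4 and a free OH on C2.

Step 7
Reactants: 10 5-(benzyloxy)-4-methoxy-7-methylnaphthalen-2-ol
Product: 11 3,8-bis(benzyloxy)-1-methoxy-6-methylnaphthalene (2,5-bis(benzyloxy)-4-methoxy-7-methylnaphthalene in the numbering of half A)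
Conditions: BnBr, K2CO3, DMF, 50 °C
Reagents that add atoms: benzyl bromide, BrCc1ccccc1
Why: Williamson etherification of the only free naphthol.

Step 8
Reactants: 11 3,8-bis(benzyloxy)-1-methoxy-6-methylnaphthalene
Product: 12 2,5-bis(benzyloxy)-4-methoxy-7-methylnaphthalene-1-carbaldehyde
Conditions: POCl3, DMF, 0 to 50 °C; then aq. NaOAc
Reagents that add atoms: N,N-dimethylformamide, CN(C)C=O; water, O
Why: Vilsmeier–Haack formylation at C1, the α-position that is ortho to the C2 benzyloxy and para to the C4 methoxy group; C3 lies between two ether groups and the other ring has a single donor.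

Step 9
Reactants: 13 methyl 2,3-dihydroxybenzoate
Product: 14 methyl 3-(benzyloxy)-2-hydroxybenzoate
Conditions: BnBr (1.05 equiv), K2CO3, acetone, rt
Reagents that add atoms: benzyl bromide, BrCc1ccccc1
Why: Williamson etherification; the 2-hydroxyl is held in a hydrogen bond to the ester carbonyl, so the 3-hydroxyl is the one alkylated.

Step 10
Reactants: 14 methyl 3-(benzyloxy)-2-hydroxybenzoate
Product: 15 methyl 3-(benzyloxy)-2-methoxybenzoate
Conditions: MeI, K2CO3, DMF, 50 °C
Reagents that add atoms: iodomethane, CI
Why: Williamson methylation of the remaining salicylate-type hydroxyl under slightly more forcing conditions.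

Step 11
Reactants: 15 methyl 3-(benzyloxy)-2-methoxybenzoate
Product: 16 3-(benzyloxy)-2-methoxybenzoic acid
Conditions: LiOH, THF/MeOH/H2O, 50 °C; then 1 M HCl
Reagents that add atoms: lithium hydroxide, [Li+].[OH-]
Why: Saponification of the methyl ester; both ether groups are inert to hydroxide.

Step 12
Reactants: 16 3-(benzyloxy)-2-methoxybenzoic acid
Product: 18 3-(benzyloxy)-N,N-diethyl-2-methoxybenzamide, via acid chloride 17 (not isolated)
Conditions: (COCl)2, DMF (cat.), CH2Cl2, 0 °C to rt; then Et2NH (3 equiv), CH2Cl2, 0 °C
Reagents that add atoms: diethylamine, CCNCC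
Why: Acid chloride formation and aminolysis give the tertiary amide that will direct the metalation.

Step 13
Reactants: 18 3-(benzyloxy)-N,N-diethyl-2-methoxybenzamide; 12 2,5-bis(benzyloxy)-4-methoxy-7-methylnaphthalene-1-carbaldehyde
Product: 21 racemic 6-(benzyloxy)-3-[2,5-bis(benzyloxy)-4-methoxy-7-methylnaphthalen-1-yl]-7-methoxy-2-benzofuran-1(3H)-one, via aryllithium 19 (not isolated), via hydroxy amide 20 (not isolated)
Conditions: s-BuLi, TMEDA, THF, −78 °C; then 12, −78 °C to rt; H2O; then TsOH·H2O, toluene, 80 °C
Reagents that add atoms: none
Why: Directed ortho-metalation: the diethylamide guides lithiation to its only free ortho position, para to the benzyloxy group, and 19 adds to the non-enolisable aldehyde. Acid then closes the γ-hydroxy amide 20 to the phthalide with loss of diethylamine; the carbinol stereocentre forms as a racemate and is erased in step 14.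

Step 14
Reactants: 21 racemic 6-(benzyloxy)-3-[2,5-bis(benzyloxy)-4-methoxy-7-methylnaphthalen-1-yl]-7-methoxy-2-benzofuran-1(3H)-one; 22 tert-butyl (E)-but-2-enoate
Product: 25 tert-butyl 7-(benzyloxy)-4-[2,5-bis(benzyloxy)-4-methoxy-7-methylnaphthalen-1-yl]-1-hydroxy-8-methoxy-3-methylnaphthalene-2-carboxylate, via lithiated phthalide 23 (not isolated), via hydroxy keto ester 24 (not isolated)
Conditions: LiN(i-Pr)2 (1.1 equiv), THF, −78 °C; then 22 (1.5 equiv), −78 to 0 °C; AcOH; then camphorsulfonic acid (10 mol %), CH2Cl2, rt
Reagents that add atoms: none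
Why: Proposed new method: the amide base removes the C3 proton of 21, which is benzylic, α to the lactone oxygen and acidified through the ring by the lactone carbonyl, to give anion 23; 23 adds through C3 to the β-carbon of 22 (bond C1'–C2'), and the resulting tert-butyl ester enolate attacks the lactone carbonyl (bond C3'–C4') in a 6-(enolexo)-exo-trig Dieckmann closure whose tetrahedral intermediate collapses to the C4' ketone and the C1' alkoxide, the acidic β-keto ester proton then quenching the alkoxide so that the sequence runs forward to 24. The closest known reactions are the Hauser–Kraus annulation of 3-cyano- and 3-sulfonylphthalides, the Staunton–Weinreb annulation of toluate anions and the acid-finished annulation of 3-unsubstituted phthalide anions with Michael acceptors; new here is a phthalide anion that already carries a hindered aryl group on C3, so that a quaternary carbon forms in the Michael step and aromatisation must come from loss of water. Catalytic sulfonic acid ionises the tertiary, doubly benzylic C1' hydroxyl of 24, and loss of the C2' proton with enolisation of the keto ester gives the naphthol while the tert-butyl ester survives the mild acid. Regiochemistry needs nothing beyond polarity: the anionic carbon can only bond to the methyl-bearing β-carbon and the enolate carbon can only reach the lactone carbonyl, so the methyl ends on C2' beside the axis and the hydroxyl on C4' peri to the C5' methoxy group. The transient stereocentres of 24 (C1', C2', C3') are erased on aromatisation, no stereocentre remains, and the axis created here forms as the racemate. The selectivity that matters is conjugate addition over γ-deprotonation of 22 and over 1,2-addition; the tert-butyl ester blocks 1,2-attack, and complete formation of 23 at −78 °C before 22 is added keeps free amide base away from the crotonate.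

Step 15
Reactants: 25 tert-butyl 7-(benzyloxy)-4-[2,5-bis(benzyloxy)-4-methoxy-7-methylnaphthalen-1-yl]-1-hydroxy-8-methoxy-3-methylnaphthalene-2-carboxylate
Product: 26 7-(benzyloxy)-4-[2,5-bis(benzyloxy)-4-methoxy-7-methylnaphthalen-1-yl]-1-hydroxy-8-methoxy-3-methylnaphthalene-2-carboxylic acid
Conditions: CF3CO2H/CH2Cl2 (1:4), 0 °C to rt, short reaction time
Reagents that add atoms: none
Why: Acidolysis of the tert-butyl ester by loss of 2-methylpropene; aryl benzyl and methyl ethers tolerate dilute acid at this temperature for a short time.

Step 16
Reactants: 26 7-(benzyloxy)-4-[2,5-bis(benzyloxy)-4-methoxy-7-methylnaphthalen-1-yl]-1-hydroxy-8-methoxy-3-methylnaphthalene-2-carboxylic acid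
Product: 27 7-(benzyloxy)-4-[2,5-bis(benzyloxy)-4-methoxy-7-methylnaphthalen-1-yl]-8-methoxy-3-methylnaphthalen-1-ol
Conditions: Cu2O (10 mol %), 1,10-phenanthroline (20 mol %), NMP/quinoline (3:1), 160 °C, Ar
Reagents that add atoms: none
Why: Copper-catalysed protodecarboxylation of an ortho-hydroxy aromatic acid; the carboxyl on C3' is flanked by the C4' hydroxyl and the C2' methyl and sits on an electron-rich naphthol ring, which favours ipso-protonation, and the basic medium spares the benzyl ethers.

Step 17
Reactants: 27 7-(benzyloxy)-4-[2,5-bis(benzyloxy)-4-methoxy-7-methylnaphthalen-1-yl]-8-methoxy-3-methylnaphthalen-1-ol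
Product: 28 1-(4,6-dihydroxy-5-methoxy-2-methylnaphthalen-1-yl)-4-methoxy-7-methylnaphthalene-2,5-diol
Conditions: H2 (1 atm), 10% Pd/C, EtOAc/MeOH, rt; work-up under Ar
Reagents that add atoms: none
Why: Catalytic hydrogenolysis cleaves the three aryl benzyl ethers and leaves the methyl ethers and the naphthalene rings untouched under these mild conditions; the racemic axis is not affected.

## Compound list

1 | 1,1-dimethoxyethene | C=C(OC)OC | starting material
2 | 4,4-dimethoxybut-3-en-2-one | CC(=O)C=C(OC)OC | intermediate
3 | [(4,4-dimethoxybuta-1,3-dien-2-yl)oxy](trimethyl)silane | C=C(O[Si](C)(C)C)C=C(OC)OC | intermediate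
4 | 5-methylbenzene-1,3-diol (orcinol) | Cc1cc(O)cc(O)c1 | starting material
5 | 2-iodo-5-methylbenzene-1,3-diol | Cc1cc(O)c(I)c(O)c1 | intermediate
6 | 3-(benzyloxy)-2-iodo-5-methylphenol | Cc1cc(O)c(I)c(OCc2ccccc2)c1 | intermediate
7 | 3-(benzyloxy)-2-iodo-5-methylphenyl trifluoromethanesulfonate | Cc1cc(OCc2ccccc2)c(I)c(OS(=O)(=O)C(F)(F)F)c1 | intermediate
8 | 3-(benzyloxy)-5-methyl-1,2-didehydrobenzene (aryne) | CC1=CC#CC(OCc2ccccc2)=C1 | intermediate
9 | {[5-(benzyloxy)-4,4-dimethoxy-7-methyl-1,4-dihydronaphthalen-2-yl]oxy}(trimethyl)silane | COC1(OC)C=C(O[Si](C)(C)C)Cc2cc(C)cc(OCc3ccccc3)c21 | intermediate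
10 | 5-(benzyloxy)-4-methoxy-7-methylnaphthalen-2-ol | COc1cc(O)cc2cc(C)cc(OCc3ccccc3)c12 | intermediate
11 | 3,8-bis(benzyloxy)-1-methoxy-6-methylnaphthalene | COc1cc(OCc2ccccc2)cc2cc(C)cc(OCc3ccccc3)c12 | intermediate
12 | 2,5-bis(benzyloxy)-4-methoxy-7-methylnaphthalene-1-carbaldehyde | COc1cc(OCc2ccccc2)c(C=O)c2cc(C)cc(OCc3ccccc3)c12 | intermediate
13 | methyl 2,3-dihydroxybenzoate | COC(=O)c1cccc(O)c1O | starting material
14 | methyl 3-(benzyloxy)-2-hydroxybenzoate | COC(=O)c1cccc(OCc2ccccc2)c1O | intermediate
15 | methyl 3-(benzyloxy)-2-methoxybenzoate | COC(=O)c1cccc(OCc2ccccc2)c1OC | intermediate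
16 | 3-(benzyloxy)-2-methoxybenzoic acid | COc1c(OCc2ccccc2)cccc1C(=O)O | intermediate
17 | 3-(benzyloxy)-2-methoxybenzoyl chloride | COc1c(OCc2ccccc2)cccc1C(=O)Cl | intermediate
18 | 3-(benzyloxy)-N,N-diethyl-2-methoxybenzamide | CCN(CC)C(=O)c1cccc(OCc2ccccc2)c1OC | intermediate
19 | [4-(benzyloxy)-2-(diethylcarbamoyl)-3-methoxyphenyl]lithium | [Li]c1ccc(OCc2ccccc2)c(OC)c1C(=O)N(CC)CC | intermediate
20 | racemic 3-(benzyloxy)-6-{[2,5-bis(benzyloxy)-4-methoxy-7-methylnaphthalen-1-yl](hydroxy)methyl}-N,N-diethyl-2-methoxybenzamide | CCN(CC)C(=O)c1c(OC)c(OCc2ccccc2)ccc1C(O)c1c(OCc2ccccc2)cc(OC)c2c(OCc3ccccc3)cc(C)cc12 | intermediate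
21 | racemic 6-(benzyloxy)-3-[2,5-bis(benzyloxy)-4-methoxy-7-methylnaphthalen-1-yl]-7-methoxy-2-benzofuran-1(3H)-one | O=C1OC(c2c(OCc3ccccc3)cc(OC)c3c(OCc4ccccc4)cc(C)cc23)c2ccc(OCc3ccccc3)c(OC)c12 | intermediate
22 | tert-butyl (E)-but-2-enoate | C/C=C/C(=O)OC(C)(C)C | starting material
23 | {5-(benzyloxy)-1-[2,5-bis(benzyloxy)-4-methoxy-7-methylnaphthalen-1-yl]-4-methoxy-3-oxo-1,3-dihydro-2-benzofuran-1-yl}lithium | [Li]C1(c2c(OCc3ccccc3)cc(OC)c3c(OCc4ccccc4)cc(C)cc23)OC(=O)c2c(OC)c(OCc3ccccc3)ccc21 | intermediate
24 | tert-butyl 7-(benzyloxy)-4-[2,5-bis(benzyloxy)-4-methoxy-7-methylnaphthalen-1-yl]-4-hydroxy-8-methoxy-3-methyl-1-oxo-1,2,3,4-tetrahydronaphthalene-2-carboxylate (racemic mixture of diastereomers) | CC1C(C(=O)OC(C)(C)C)C(=O)c2c(OC)c(OCc3ccccc3)ccc2C1(O)c1c(OCc2ccccc2)cc(OC)c2c(OCc3ccccc3)cc(C)cc12 | intermediate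
25 | tert-butyl 7-(benzyloxy)-4-[2,5-bis(benzyloxy)-4-methoxy-7-methylnaphthalen-1-yl]-1-hydroxy-8-methoxy-3-methylnaphthalene-2-carboxylate (racemic axis) | CC(C)(C)OC(=O)c1c(C)c(-c2c(OCc3ccccc3)cc(OC)c3c(OCc4ccccc4)cc(C)cc23)c2ccc(OCc3ccccc3)c(OC)c2c1O | intermediate
26 | 7-(benzyloxy)-4-[2,5-bis(benzyloxy)-4-methoxy-7-methylnaphthalen-1-yl]-1-hydroxy-8-methoxy-3-methylnaphthalene-2-carboxylic acid (racemic axis) | OC(=O)c1c(C)c(-c2c(OCc3ccccc3)cc(OC)c3c(OCc4ccccc4)cc(C)cc23)c2ccc(OCc3ccccc3)c(OC)c2c1O | intermediate
27 | 7-(benzyloxy)-4-[2,5-bis(benzyloxy)-4-methoxy-7-methylnaphthalen-1-yl]-8-methoxy-3-methylnaphthalen-1-ol (racemic axis) | Cc1cc(O)c2c(OC)c(OCc3ccccc3)ccc2c1-c1c(OCc2ccccc2)cc(OC)c2c(OCc3ccccc3)cc(C)cc12 | intermediate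
28 | 1-(4,6-dihydroxy-5-methoxy-2-methylnaphthalen-1-yl)-4-methoxy-7-methylnaphthalene-2,5-diol (racemic axis) | COc1cc(O)c(-c2c(C)cc(O)c3c(OC)c(O)ccc23)c2cc(C)cc(O)c12 | target

## Step count and least certain steps

Total step count: 17. Longest linear sequence: 11 steps (steps 3 to 8 and 13 to 17, from orcinol 4).

**Step 14 (key step).** The most likely failure is that the hindered tertiary anion 23 takes a γ-proton from 22, or that the Michael addition reverses, faster than the quaternary carbon next to a tertiary one is formed; the Dieckmann closure then never starts and 21 is returned.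
Fallback, from 21 back to 25, with a secondary benzylic anion in the established Staunton–Weinreb manifold:
- Ionic hydrogenation of the lactone C3–O bond of 21 (Et3SiH, CF3CO2H, CH2Cl2, 0 °C) should give 3-(benzyloxy)-6-{[2,5-bis(benzyloxy)-4-methoxy-7-methylnaphthalen-1-yl]methyl}-2-methoxybenzoic acid F1.
- Methylation (MeI, K2CO3, DMF) gives methyl 3-(benzyloxy)-6-{[2,5-bis(benzyloxy)-4-methoxy-7-methylnaphthalen-1-yl]methyl}-2-methoxybenzoate F2.
- Deprotonation of the diarylmethane carbon with LiN(i-Pr)2 and reaction with 22 (Michael addition, then Dieckmann closure onto the methyl ester) gives tert-butyl 7-(benzyloxy)-4-[2,5-bis(benzyloxy)-4-methoxy-7-methylnaphthalen-1-yl]-1-hydroxy-8-methoxy-3-methyl-3,4-dihydronaphthalene-2-carboxylate F3.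
- Dehydrogenation of this β-keto ester by α-selenenylation and selenoxide elimination (PhSeCl, pyridine; then H2O2) gives 25.

**Step 13.** Two things can go wrong: deprotonation at the benzylic CH2 of the benzyl ether competes with ring lithiation, and the hindered aryllithium 19 adds slowly to a hindered, donor-deactivated aldehyde.
Fallback, from 15 (with 12) back to 21, using halogen–magnesium exchange instead of deprotonation and no alkyllithium:
- Bromination of 15 with NBS in DMF, expected para to the benzyloxy group because the flanked 2-methoxy group is twisted out of conjugation, gives methyl 3-(benzyloxy)-6-bromo-2-methoxybenzoate F4.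
- Bromine–magnesium exchange with i-PrMgCl·LiCl (THF, −20 to 0 °C) and addition to 12 gives an alkoxide that closes onto the neighbouring methyl ester, forming 21 directly.

**Step 6.** Aryne 8 may be consumed by [2+2] addition at the ketene-acetal double bond or by ene-type pathways, or the alkyllithium may attack the silyl enol ether, so that little of the [4+2] adduct forms.
Fallback, from 6 back to 11, replacing the cycloaddition by insertion and condensation:
- One-pot O-silylation, iodine–lithium exchange with shift of silicon from oxygen to carbon, and triflation ((Me3Si)2NH; n-BuLi, THF, −78 °C; (CF3SO2)2O) gives 3-(benzyloxy)-5-methyl-2-(trimethylsilyl)phenyl trifluoromethanesulfonate F5.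
- CsF in MeCN at 80 °C with methyl 3-oxobutanoate inserts the aryne into the C–C bond of the keto ester (acyl-alkylation, acetyl group next to the benzyloxy group) to give methyl 2-[2-acetyl-3-(benzyloxy)-5-methylphenyl]acetate F6.
- NaOMe in MeOH closes the ring by intramolecular Claisen condensation to 8-(benzyloxy)-6-methylnaphthalene-1,3-diol F7.
- Benzylation of the unhindered 3-hydroxyl (BnBr, 1 equiv, K2CO3), the 1-hydroxyl being hydrogen-bonded to the peri ether oxygen, gives 3,8-bis(benzyloxy)-6-methylnaphthalen-1-ol F8.
- Methylation (MeI, K2CO3, DMF) gives 11.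

**Step 16 (with step 15).** Decarboxylation of the aromatic hydroxy acid may need temperatures at which benzyl groups migrate or are lost. In step 15 the tert-butyl cation may alkylate the electron-rich rings.
Fallback, from 21 back to 27, moving the decarboxylation to the non-aromatic β-keto ester stage:
- Step 14 is run with prop-2-en-1-yl (E)-but-2-enoate in place of 22 and quenched with AcOH without the dehydrating acid, to give prop-2-en-1-yl 7-(benzyloxy)-4-[2,5-bis(benzyloxy)-4-methoxy-7-methylnaphthalen-1-yl]-4-hydroxy-8-methoxy-3-methyl-1-oxo-1,2,3,4-tetrahydronaphthalene-2-carboxylate F9.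
- Palladium-catalysed deallylation with decarboxylation (Pd(PPh3)4, HCO2H/Et3N, THF, rt) gives 7-(benzyloxy)-4-[2,5-bis(benzyloxy)-4-methoxy-7-methylnaphthalen-1-yl]-4-hydroxy-8-methoxy-3-methyl-3,4-dihydronaphthalen-1(2H)-one F10.
- Camphorsulfonic acid in CH2Cl2 dehydrates and enolises F10 to 27.

## Further compounds

F1 | step 14 | 3-(benzyloxy)-6-{[2,5-bis(benzyloxy)-4-methoxy-7-methylnaphthalen-1-yl]methyl}-2-methoxybenzoic acid | OC(=O)c1c(OC)c(OCc2ccccc2)ccc1Cc1c(OCc2ccccc2)cc(OC)c2c(OCc3ccccc3)cc(C)cc12
F2 | step 14 | methyl 3-(benzyloxy)-6-{[2,5-bis(benzyloxy)-4-methoxy-7-methylnaphthalen-1-yl]methyl}-2-methoxybenzoate | COC(=O)c1c(OC)c(OCc2ccccc2)ccc1Cc1c(OCc2ccccc2)cc(OC)c2c(OCc3ccccc3)cc(C)cc12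
F3 | step 14 | tert-butyl 7-(benzyloxy)-4-[2,5-bis(benzyloxy)-4-methoxy-7-methylnaphthalen-1-yl]-1-hydroxy-8-methoxy-3-methyl-3,4-dihydronaphthalene-2-carboxylate (racemic mixture of diastereomers) | CC1C(c2c(OCc3ccccc3)cc(OC)c3c(OCc4ccccc4)cc(C)cc23)c2ccc(OCc3ccccc3)c(OC)c2C(O)=C1C(=O)OC(C)(C)C
F4 | step 13 | methyl 3-(benzyloxy)-6-bromo-2-methoxybenzoate | COC(=O)c1c(Br)ccc(OCc2ccccc2)c1OC
F5 | step 6 | 3-(benzyloxy)-5-methyl-2-(trimethylsilyl)phenyl trifluoromethanesulfonate | Cc1cc(OCc2ccccc2)c([Si](C)(C)C)c(OS(=O)(=O)C(F)(F)F)c1
F6 | step 6 | methyl 2-[2-acetyl-3-(benzyloxy)-5-methylphenyl]acetate | COC(=O)Cc1cc(C)cc(OCc2ccccc2)c1C(C)=O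
F7 | step 6 | 8-(benzyloxy)-6-methylnaphthalene-1,3-diol | Oc1cc(O)c2c(OCc3ccccc3)cc(C)cc2c1
F8 | step 6 | 3,8-bis(benzyloxy)-6-methylnaphthalen-1-ol | Oc1cc(OCc2ccccc2)cc2cc(C)cc(OCc3ccccc3)c12
F9 | step 16 | prop-2-en-1-yl 7-(benzyloxy)-4-[2,5-bis(benzyloxy)-4-methoxy-7-methylnaphthalen-1-yl]-4-hydroxy-8-methoxy-3-methyl-1-oxo-1,2,3,4-tetrahydronaphthalene-2-carboxylate (racemic mixture of diastereomers) | C=CCOC(=O)C1C(C)C(O)(c2c(OCc3ccccc3)cc(OC)c3c(OCc4ccccc4)cc(C)cc23)c2ccc(OCc3ccccc3)c(OC)c2C1=O
F10 | step 16 | 7-(benzyloxy)-4-[2,5-bis(benzyloxy)-4-methoxy-7-methylnaphthalen-1-yl]-4-hydroxy-8-methoxy-3-methyl-3,4-dihydronaphthalen-1(2H)-one (racemic mixture of diastereomers) | CC1CC(=O)c2c(OC)c(OCc3ccccc3)ccc2C1(O)c1c(OCc2ccccc2)cc(OC)c2c(OCc3ccccc3)cc(C)cc12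
A1 | alternative 1 | {[1-[4,6-bis(benzyloxy)-5-methoxy-2-methylnaphthalen-1-yl]-4,4-dimethoxybuta-1,3-dien-2-yl]oxy}(trimethyl)silane | COC(OC)=CC(O[Si](C)(C)C)=Cc1c(C)cc(OCc2ccccc2)c2c(OC)c(OCc3ccccc3)ccc12
A2 | alternative 1 | 5-(benzyloxy)-1-[4,6-bis(benzyloxy)-5-methoxy-2-methylnaphthalen-1-yl]-4-methoxy-7-methylnaphthalen-2-ol | COc1cc(O)c(-c2c(C)cc(OCc3ccccc3)c3c(OC)c(OCc4ccccc4)ccc23)c2cc(C)cc(OCc3ccccc3)c12
A3 | alternative 2 | 4-{3-(benzyloxy)-6-[2,5-bis(benzyloxy)-4-methoxy-7-methylnaphthalene-1-carbonyl]-2-methoxyphenyl}-4-oxobutanal | O=CCCC(=O)c1c(OC)c(OCc2ccccc2)ccc1C(=O)c1c(OCc2ccccc2)cc(OC)c2c(OCc3ccccc3)cc(C)cc12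
A4 | alternative 2 | 6-(benzyloxy)-1-[2,5-bis(benzyloxy)-4-methoxy-7-methylnaphthalen-1-yl]-4-hydroxy-5-methoxynaphthalene-2-carbaldehyde | O=Cc1cc(O)c2c(OC)c(OCc3ccccc3)ccc2c1-c1c(OCc2ccccc2)cc(OC)c2c(OCc3ccccc3)cc(C)cc12
A5 | alternative 3 | {[5-(benzyloxy)-1-[2,5-bis(benzyloxy)-4-methoxy-7-methylnaphthalen-1-yl]-4-methoxy-2-methyl-1H-inden-3-yl]oxy}(trimethyl)silane (racemic) | CC1=C(O[Si](C)(C)C)c2c(OC)c(OCc3ccccc3)ccc2C1c1c(OCc2ccccc2)cc(OC)c2c(OCc3ccccc3)cc(C)cc12
A6 | alternative 3 | 7-(benzyloxy)-4-[2,5-bis(benzyloxy)-4-methoxy-7-methylnaphthalen-1-yl]-2-bromo-8-methoxy-3-methylnaphthalen-1-ol | Cc1c(Br)c(O)c2c(OC)c(OCc3ccccc3)ccc2c1-c1c(OCc2ccccc2)cc(OC)c2c(OCc3ccccc3)cc(C)cc12
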